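Atom labels used below: ring A carries the ether oxygen at A1, a hydroxyl at A3 and the chain at A5. Ring B carries the ether oxygen at B1, hydroxyls at B2 and B4 and the chain at B6. The chain runs from C1 (on B6) to C14 (on A5). In the section on the alternatives, a label from A1 to A7 that follows the word "compound" is a compound label; ring positions are written as bonds or are called "position".

## Analysis of the target

The target, C26H36O4, is a 20-membered ansa-diaryl ether whose large ring runs through A5, A6 and A1 of ring A, the ether oxygen, B1 and B6 of ring B and the fourteen methylene carbons C1 to C14. It has no stereocentre, and a tether of fourteen methylenes is too long to hold the two rings as separable atropisomers, so the synthesis carries no stereochemical problem. The sensitive part is the set of three free phenols, above all the 1,2,4-trioxygenated ring B, which air oxidises readily once it is deprotonated. Two things make the synthesis hard: the ether oxygen sits on B1, a carbon flanked on both sides by the B2 hydroxyl and the chain on B6, and a 20-membered ring has to be closed against a large entropic cost. The strategy rests on a hidden symmetry: if the O–B1 bond is replaced by O–H and B1–H, the two rings become the same 5-alkylresorcinol, joined through C1 to C14. The target is therefore the intramolecular dehydro-dimer of one symmetric bis-resorcinol, in which a ring A oxygen is bound to the 4-position of ring B (B1, equivalent to B5 before the coupling).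

## Retrosynthetic reasoning

**From 9 to 8.** The ring hydrogens at A2, A4, A6, B3 and B5 of 9 are replaced by bromine, which gives the pentabromide 8. These bromines are what an oxidative coupling of a fully blocked precursor leaves behind. The forward reaction has to cleave five aryl C–Br bonds by hydrogenolysis without touching the diaryl ether.

**From 8 to 7.** Ring B of 8 is taken back to its oxidised form 7, in which B1 is an sp3 carbon carrying both the aryloxy group and a bromine, and B4 is a carbonyl. No skeletal bond changes. A coupling at a brominated ring carbon must deliver an ipso-substituted dienone, and this step accounts for it. The forward reaction is a two-electron reduction that expels bromide from B1 and restores the arene.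

**From 7 to 6.** The O–B1 bond is cut. It is the only bond whose cleavage leads to a symmetric precursor, the hexabromide 6. A cut in the chain, or a cut of the ether in the sense of an aryl halide plus a phenol, would call for two different rings made separately and differentiated at three oxygens. In 6 the two rings, the two hydroxyls of each ring and the carbons B1 and B5 are pairwise equivalent, so no protecting group or differentiation is needed. The forward reaction must remove two electrons and two protons, form the C–O bond at B1 and not at B3, do so within one molecule, and compete with the solvent. The six bromines close off every C–C coupling site.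

**From 6 to 5.** The six C–Br bonds are removed, which gives the bis-resorcinol 5. The forward reaction is an exhaustive electrophilic bromination, for which a 5-alkylresorcinol is activated at exactly the three positions concerned.

**From 5 to 4.** The four phenols are masked as methyl ethers (4), so that the tether can be built with organometallic reagents. The forward reaction is a fourfold Lewis-acid ether cleavage.

**From 4 to 3 and 2, and from 3 to 1.** The bonds C1–C2 and C13–C14 are cut, one carbon away from each ring. This gives two molecules of the benzylic electrophile 2 and one molecule of the C12 bis-nucleophile 3, which comes from the dibromide 1. The cut is placed there because the benzylic bromide is the best electrophile available and because both ends are made in one operation. The forward reaction is a double copper-catalysed sp3–sp3 coupling, in which each end of 3 takes up one molecule of 2.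

## Alternatives that were turned down

Alternative 1: Ring A itself is taken apart at the bonds A2–A3 and A1–A6, with A3–A4 broken and re-formed on the way.
- Disconnection: the ether oxygen arrives on the aryl ethynyl ether of ring B, compound A3, and ring positions A3 to A6 come from the 3-alkylcyclobutenone, compound A2.
- Forward key step: heating compound A2 with compound A3 in toluene (Danheiser benzannulation) should open the four-membered ring and add the alkyne. A four-electron ring opening and a six-electron closure then give the phenol, compound A1. Ring-closing metathesis of its two terminal alkenes (11 + 5 − 2 = 14 chain carbons), hydrogenation and demethylation would follow.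
- For: the mechanism fixes the 1,3,5-pattern of ring A, and the hindered B1–O bond is never made by a cross-coupling. Metathesis is a more predictable ring closure than an anodic coupling, so on the certainty of both the ether and the macrocycle this alternative is stronger.
- Against: compound A2 and compound A3 each need several steps, the ynol ether is sensitive, and three steps follow the benzannulation. The sequence is about twice as long.
- Comparison: the chosen strategy offers six steps from two catalogue compounds, with symmetry doing the work of the protecting groups and of the fragment synthesis.

Alternative 2: The C–O bonds at positions A3 and B4 are removed, leaving the deoxy macrocycle, compound A5.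
- Forward key step: compound A5 is borylated with B2pin2 and [Ir(OMe)(cod)]2/4,4'-di-tert-butyl-2,2'-bipyridine, and both C–B bonds are oxidised with KHSO5 in the same flask to give the B2 methyl ether of the target, compound A4. Cleavage of that methyl ether would follow.
- For: each ring has exactly one C–H bond without an ortho neighbour (positions A3 and B4), so the sites of borylation are predictable on steric grounds. On regiochemical certainty this alternative is stronger than the chosen one.
- Against: it solves neither hard problem. Compound A5 still contains the hindered diaryl ether and the 20-membered ring, so a complete macrocycle synthesis must come first. Oxygens that come for free in 3,5-dioxygenated building blocks are instead installed late with an iridium catalyst, and both borylations must go to completion on a large, flexible substrate.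
- Comparison: the chosen strategy uses the same oxygens to drive the ring closure and gains them at no cost in steps.

Alternative 3: The chain is cut at C5–C6, with C4 to C7 as a 1,3-diyne and C13–C14 as an aryl alkyne.
- Forward key step: slow addition of the bis-terminal alkyne, compound A7, to Cu(OAc)2 in pyridine couples the two alkyne ends and gives the macrocyclic triyne, compound A6. Hydrogenation of the three alkynes and demethylation would follow.
- For: this is a classical large-ring closure, it forms a C–C bond far from the hindered ether, and it creates no geometric isomers. On the reliability of the ring-closing event it is stronger.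
- Against: compound A7 requires an intermolecular ether synthesis at the hindered B1 and three separately installed alkyne units. The rigid diyne and aryl alkyne must fit into a 20-membered ring that also contains a meta-bridged arene. The linear length is roughly double.
- Comparison: the chosen strategy makes the difficult C–O bond and the macrocycle in one event from a precursor that is three steps old.

Key step: step 4

Remark: 7 is written as its 2,5-dienone tautomer (carbonyl at B4, enol at B2). The 2,4-dienone tautomer (carbonyl at B2, enol at B4) is the same substance for every purpose of the route.

## Route

Step 1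
Reactants: 1 1,12-dibromododecane; 2 3,5-dimethoxybenzyl bromide (two molecules for each molecule of 1)
Product: 4 1,14-bis(3,5-dimethoxyphenyl)tetradecane, via dodecane-1,12-diylbis(magnesium bromide) 3 (not isolated)
Conditions: 1, Mg turnings (excess), THF, reflux; then solution of 3 added to 2 (2.2 equiv), Li2CuCl4 (cat.), THF, −10 °C to rt
Reagents that add atoms: magnesium (two atoms per molecule of 1, held only in intermediate 3), [Mg]; 3,5-dimethoxybenzyl bromide (the second molecule of 2, which supplies the arylmethyl group for the other chain end), COc1cc(CBr)cc(OC)c1
Why: Kochi coupling, a copper-catalysed sp3–sp3 cross-coupling of an alkyl Grignard reagent with a benzylic bromide; the benzylic C–Br bond is the most reactive electrophile present and aryl methyl ethers are inert to Grignard reagents. Each C–Mg end of 3 takes up one molecule of 2, so 4 holds the twelve carbons of 1 and two 3,5-dimethoxybenzyl units, and one operation forms C1–C2 and C13–C14 and sets the whole fourteen-carbon tether.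

Step 2
Reactants: 4 1,14-bis(3,5-dimethoxyphenyl)tetradecane
Product: 5 5,5'-(tetradecane-1,14-diyl)bis(benzene-1,3-diol)
Conditions: BBr3 (6 equiv), CH2Cl2, −78 °C to rt; then H2O
Reagents that add atoms: none
Why: Lewis-acid cleavage of aryl methyl ethers (BBr3 demethylation): boron binds the ether oxygen and bromide attacks the methyl group; the saturated tether offers no competing site.

Step 3
Reactants: 5 5,5'-(tetradecane-1,14-diyl)bis(benzene-1,3-diol)
Product: 6 1,14-bis(2,4,6-tribromo-3,5-dihydroxyphenyl)tetradecane
Conditions: Br2 (6.1 equiv), AcOH, rt, dark; aq. NaHSO3 work-up
Reagents that add atoms: bromine (six molecules, each leaves one bromine atom in 6), BrBr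
Why: Electrophilic aromatic bromination; in a 5-alkylresorcinol every free ring carbon is ortho or para to both hydroxyls, so three bromines should enter each ring without a catalyst. Any bromodienone from over-bromination is returned to 6 by the NaHSO3 wash.

Step 4
Reactants: 6 1,14-bis(2,4,6-tribromo-3,5-dihydroxyphenyl)tetradecane
Product: 7 macrocyclic bromo quinol ether: ring A (A2, A4, A6 tribromo, A3–OH, A5 chain) bound through its A1 oxygen to the sp3 carbon B1 of a 2,4,6-tribromo-3-hydroxycyclohexa-2,5-dien-1-one (B1 carries Br and O-aryl, B2 enol OH, B3–Br, B4 C=O, B5–Br, B6 chain); racemic at B1
Conditions: constant-current electrolysis, undivided cell, glassy-carbon anode, Pt cathode, LiClO4 (0.1 M), dry MeOH, about 1 mM in 6, low current density, about 2 F/mol, rt, N2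
Reagents that add atoms: none
Why: Proposed new method: two-electron anodic oxidation (electron, proton, electron) of one tribromoresorcinol ring of 6 should give a phenoxonium ion with positive charge at B1, B3 and B5; since all three carry bromine, C–C pairing and ring substitution are shut off and only addition of a heteroatom to a brominated carbon is left. A hydroxyl oxygen of the other, still neutral ring adds at B1 and loses its proton, which gives 7 (O–B1 bond, B4 carbonyl, B2 enol); pairing of a ring A phenoxyl radical with spin density at B1 of an oxidised ring B would end at the same compound. The closest known reaction type is the anodic C–O coupling of 2,6-dihalo-4-alkylphenols to aryloxy-halodienones, which has also been used to close macrocyclic diaryl ethers; the new element is the substrate class, a 2,4,6-tribromoresorcinol, whose cation is not stabilised by the second, meta hydroxyl. The 20-membered ring closes by addition of oxygen to a trigonal carbon of a delocalised cation; a ring of this size has no stereoelectronic constraint, so the cost is entropic and is met by millimolar concentration and a low current density that keeps the cation concentration small. B1 becomes a stereocentre (Br, O-aryl, B2, B6) with no controlling element; 7 is racemic and the centre is removed in step 5. Two selectivities are needed: the ring A oxygen instead of solvent, and B1 instead of B3. B1 is para to one ring B oxygen, the usual site at which a phenoxonium ion takes up a nucleophile, it has a symmetry twin in B5 that leads to the same product, and attack there leaves a cross-conjugated vinylogous acid, whereas B3 is ortho to both oxygens; the symmetry of 6 makes every productive combination of ring, oxygen and carbon converge on 7. Charge is held near 2 F/mol because ring A of 7 still has a free hydroxyl and could be oxidised further.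

Step 5
Reactants: 7 macrocyclic bromo quinol ether (used crude)
Product: 8 A2,A4,A6,B3,B5-pentabromo derivative of the target (20-membered diaryl ether with A3, B2 and B4 hydroxyls)
Conditions: Zn dust, AcOH, rt
Reagents that add atoms: none
Why: Dissolving-metal reduction of a bromo dienone: Zn transfers two electrons, bromide leaves from B1 and ring B regains aromaticity as the B4 phenol. Bromide is a far better leaving group than the aryloxide, and aryl C–Br bonds are inert to Zn/AcOH at room temperature; the racemic centre at B1 disappears here.

Step 6
Reactants: 8 pentabromo macrocyclic diaryl ether
Product: 9 target, 20-membered diaryl ether with hydroxyls at A3, B2 and B4 (CNP0173380.0)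
Conditions: H2 (1 atm), 10% Pd/C, Et3N (excess), degassed MeOH, rt; acidic work-up under N2
Reagents that add atoms: none
Why: Heterogeneous catalytic hydrogenolysis of aryl C–Br bonds (hydrodehalogenation); Et3N binds the HBr so that the catalyst stays active. Diaryl ether C–O bonds and the arene rings are not reduced at 1 atm and room temperature.

## Compound list

1 | 1,12-dibromododecane | BrCCCCCCCCCCCCBr | starting material
2 | 3,5-dimethoxybenzyl bromide | COc1cc(CBr)cc(OC)c1 | starting material
3 | dodecane-1,12-diylbis(magnesium bromide) | Br[Mg]CCCCCCCCCCCC[Mg]Br | intermediate
4 | 1,14-bis(3,5-dimethoxyphenyl)tetradecane | COc1cc(CCCCCCCCCCCCCCc2cc(OC)cc(OC)c2)cc(OC)c1 | intermediate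
5 | 5,5'-(tetradecane-1,14-diyl)bis(benzene-1,3-diol) | Oc1cc(O)cc(CCCCCCCCCCCCCCc2cc(O)cc(O)c2)c1 | intermediate
6 | 1,14-bis(2,4,6-tribromo-3,5-dihydroxyphenyl)tetradecane | Oc1c(Br)c(O)c(Br)c(CCCCCCCCCCCCCCc2c(Br)c(O)c(Br)c(O)c2Br)c1Br | intermediate
7 | macrocyclic 4-aryloxy-2,4,6-tribromo-3-hydroxycyclohexa-2,5-dienone (O–B1 bond, racemic at B1) | Oc1c(Br)c2c(Br)c(c1Br)OC1(Br)C(O)=C(Br)C(=O)C(Br)=C1CCCCCCCCCCCCCC2 | intermediate
8 | A2,A4,A6,B3,B5-pentabromo macrocyclic diaryl ether | Oc1c(Br)c2c(Br)c(c1Br)Oc1c(O)c(Br)c(O)c(Br)c1CCCCCCCCCCCCCC2 | intermediate
9 | CNP0173380.0, 20-membered diaryl ether with A3, B2 and B4 hydroxyls | Oc1cc2cc(c1)Oc1c(O)cc(O)cc1CCCCCCCCCCCCCC2 | target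

## Step count and least certain steps

Total step count: 6. Longest linear sequence: 6 steps (1 to 9; two molecules of 2 enter in step 1).

**Step 4 (key step, proposed new method).** Several processes may compete with the ring closure:
- Capture of the ring B cation by methanol or traces of water instead of the remote ring A hydroxyl, followed by loss of bromine and quinone formation. The cation is not stabilised by its meta hydroxyl and is short-lived, while the nucleophile is a hindered, acidic 2,6-dibromophenol.
- Addition at B3 instead of B1.
- Intermolecular coupling to oligomers, with fouling of the anode.
- Further oxidation of ring A after ring closure.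
- Cathodic reduction of 7 in the undivided cell, which would only anticipate step 5.

Fallback (known chemistry; sets out from 2 and comes back to the route at 9): the diaryl ether is made first between two separate rings, and the macrocycle is closed in the chain by olefin metathesis. 7-Bromohept-1-ene (C=CCCCCCBr) is converted with Mg in THF into hept-6-en-1-ylmagnesium bromide F1, which is coupled with 2 under Li2CuCl4 catalysis to 1,3-dimethoxy-5-(oct-7-en-1-yl)benzene F2. One portion of this arene is mono-demethylated with NaSEt in DMF at 140 °C to 3-methoxy-5-(oct-7-en-1-yl)phenol F3. The other portion is iodinated with N-iodosuccinimide (cat. CF3CO2H, MeCN, 0 °C) at the ring carbon between the chain and a methoxy group, para to the other methoxy group, which gives 2-iodo-1,5-dimethoxy-3-(oct-7-en-1-yl)benzene F4. Ullmann coupling of the phenol with the iodide (CuI, picolinic acid, K3PO4, DMSO, 100 °C) should give 1,5-dimethoxy-2-[3-methoxy-5-(oct-7-en-1-yl)phenoxy]-3-(oct-7-en-1-yl)benzene F5. Ring-closing metathesis with the second-generation Grubbs catalyst (CH2Cl2, 40 °C, 1 mM) should close the 20-membered cycloalkene F6 (C7=C8, E/Z mixture). H2 over Pd/C saturates it to the tri-O-methyl ether of the target F7, and BBr3 in CH2Cl2 cleaves the three methyl ethers to give 9.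

**Step 1.** Wurtz-type chain coupling during formation of 3, or incomplete insertion at the second terminus, would shorten or cap the tether. Homocoupling of the benzylic bromide through halogen–metal exchange would consume 2 and leave mono-coupled material.

Fallback (sets out from 1 and comes back at 4): the benzylic bonds are formed as alkenes by a double Wittig reaction. 1 and PPh3 (2.2 equiv) in refluxing MeCN give dodecane-1,12-diylbis(triphenylphosphonium) dibromide F8. NaN(SiMe3)2 in THF converts this salt into the bis-ylide dodecane-1,12-diylidenebis(triphenylphosphorane) F9. The bis-ylide reacts in the same flask with two molecules of 3,5-dimethoxybenzaldehyde (COc1cc(C=O)cc(OC)c1) to give 1,14-bis(3,5-dimethoxyphenyl)tetradeca-1,13-diene F10 (E/Z mixture). H2 over Pd/C in EtOAc then gives 4.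

**Step 6.** The hydrogenolysis may stall at partly brominated stages, because all five C–Br bonds have two ortho substituents and the accumulating bromide salt deactivates the catalyst. The deprotonated triphenol may also be oxidised by air during work-up.

Fallback (sets out from 8 and comes back at 9): the phenols are protected, the bromines are removed by a radical chain instead of on a metal surface, and the product is purified as a stable ester. Ac2O in pyridine with 4-(dimethylamino)pyridine converts 8 into the A3,B2,B4-triacetate of the pentabromide F11. Bu3SnH (excess, high concentration) with AIBN in toluene at 100 °C replaces the five bromines by hydrogen and gives the triacetate of the target F12. K2CO3 in degassed MeOH, followed by acidification, releases 9.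

**Step 5.** Electron transfer may expel the ring A aryloxide instead of bromide and so reopen the macrocycle. 7 may also decompose on standing in acid, since it is a positive-bromine donor.

Fallback (sets out from 7 and comes back at 9; no new compound): crude 7 is submitted directly to H2, Pd/C and Et3N in MeOH. The labile B1–Br bond should be hydrogenolysed first, with aromatisation, and the five aryl bromides after it, so that the dissolving-metal step and the isolation of 8 are bypassed.

## Further compounds

F1 | step 4 | hept-6-en-1-ylmagnesium bromide | C=CCCCCC[Mg]Br
F2 | step 4 | 1,3-dimethoxy-5-(oct-7-en-1-yl)benzene | COc1cc(CCCCCCC=C)cc(OC)c1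
F3 | step 4 | 3-methoxy-5-(oct-7-en-1-yl)phenol | COc1cc(O)cc(CCCCCCC=C)c1
F4 | step 4 | 2-iodo-1,5-dimethoxy-3-(oct-7-en-1-yl)benzene | COc1cc(OC)c(I)c(CCCCCCC=C)c1
F5 | step 4 | 1,5-dimethoxy-2-[3-methoxy-5-(oct-7-en-1-yl)phenoxy]-3-(oct-7-en-1-yl)benzene | COc1cc(CCCCCCC=C)cc(Oc2c(OC)cc(OC)cc2CCCCCCC=C)c1
F6 | step 4 | 20-membered cycloalkene, C7=C8 (E/Z mixture), A3, B2 and B4 oxygens as methyl ethers | COc1cc2cc(c1)Oc1c(OC)cc(OC)cc1CCCCCCC=CCCCCCC2
F7 | step 4 | tri-O-methyl ether of the target (A3, B2, B4 methoxy) | COc1cc2cc(c1)Oc1c(OC)cc(OC)cc1CCCCCCCCCCCCCC2
F8 | step 1 | dodecane-1,12-diylbis(triphenylphosphonium) dibromide | [Br-].[Br-].c1ccccc1[P+](c1ccccc1)(c1ccccc1)CCCCCCCCCCCC[P+](c1ccccc1)(c1ccccc1)c1ccccc1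
F9 | step 1 | dodecane-1,12-diylidenebis(triphenylphosphorane) | c1ccccc1P(c1ccccc1)(c1ccccc1)=CCCCCCCCCCCC=P(c1ccccc1)(c1ccccc1)c1ccccc1
F10 | step 1 | 1,14-bis(3,5-dimethoxyphenyl)tetradeca-1,13-diene (E/Z mixture) | COc1cc(C=CCCCCCCCCCCC=Cc2cc(OC)cc(OC)c2)cc(OC)c1
F11 | step 6 | A3,B2,B4-triacetate of the pentabromo macrocycle | CC(=O)Oc1c(Br)c2c(Br)c(c1Br)Oc1c(OC(C)=O)c(Br)c(OC(C)=O)c(Br)c1CCCCCCCCCCCCCC2
F12 | step 6 | A3,B2,B4-triacetate of the target | CC(=O)Oc1cc2cc(c1)Oc1c(OC(C)=O)cc(OC(C)=O)cc1CCCCCCCCCCCCCC2
F0 | step 5 | none | none
A1 | alternative 1 | 3-[2,4-dimethoxy-6-(pent-4-en-1-yl)phenoxy]-5-(undec-10-en-1-yl)phenol | C=CCCCCCCCCCc1cc(O)cc(Oc2c(OC)cc(OC)cc2CCCC=C)c1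
A2 | alternative 1 | 3-(undec-10-en-1-yl)cyclobut-2-en-1-one | C=CCCCCCCCCCC1=CC(=O)C1
A3 | alternative 1 | 2-(ethynyloxy)-1,5-dimethoxy-3-(pent-4-en-1-yl)benzene | C#COc1c(OC)cc(OC)cc1CCCC=C
A4 | alternative 2 | target with the B2 hydroxyl as methyl ether | COc1cc(O)cc2c1Oc1cc(O)cc(c1)CCCCCCCCCCCCCC2
A5 | alternative 2 | deoxy macrocycle (no oxygen at A3 and B4, B2 methoxy) | COc1cccc2c1Oc1cccc(c1)CCCCCCCCCCCCCC2
A6 | alternative 3 | macrocyclic triyne (C4–C7 diyne, C13–C14 alkyne, trimethyl ether) | COc1cc2cc(c1)Oc1c(OC)cc(OC)cc1CCCC#CC#CCCCCCC#C2
A7 | alternative 3 | 1,5-dimethoxy-2-[3-methoxy-5-(nona-1,8-diyn-1-yl)phenoxy]-3-(pent-4-yn-1-yl)benzene | COc1cc(C#CCCCCCC#C)cc(Oc2c(OC)cc(OC)cc2CCCC#C)c1
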